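**Retrosynthetic overview**

1. The route rests on ring A of the flavone half, a 2-aryl phloroglucinol: C8 carries ring B of the flavanone, C7 an OMe, C5 an OH and C8a the pyranone oxygen O1, so three oxygens have to be told apart.
2. Ring A is made first by benzannulation of aryl methoxyacetylene 6 with 3-ethoxycyclobutenone 7 (new bonds C8–C8a and C6–C7); it delivers C8a–OH free, C7–OMe and C5–OEt in one operation.
3. The pyranone ring follows: ortho-formylation at C4a, acetylide addition, oxidation and 6-endo closure of the o-hydroxyaryl ynone (O1–C2).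
4. The C–Br bond para to the ring B oxygen becomes a boronic acid; rhodium-catalysed asymmetric 1,4-addition to preformed 5-hydroxy-7-methoxychromone 27 forms the C1'–C2 bond of the flavanone and sets (2S).
5. Precursor 6 comes from 4-bromo-2-iodophenol by benzylation and Negishi coupling at C–I; a bromide replaces the masked aldehyde as the spectator handle on ring B, and hydrogenolysis ends the route.

Key step: step 3

Assumption: the biaryl axis (three ortho substituents, none bulky) is taken not to be a stable stereogenic element, as the target carries no axial descriptor.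
Assumption: the (S)-bisphosphine is taken to direct the aryl group to the chromone face that gives (2S), by analogy with arylation of cyclohexenone under (S)-biaryl bisphosphines; should the sense be opposite, the (R)-ligand is used.

**Route**

Step 1
Reactants: 1 4-bromo-2-iodophenol
Product: 2 1-(benzyloxy)-4-bromo-2-iodobenzene
Conditions: BnBr, K2CO3, DMF, rt
Reagents that add atoms: benzyl bromide, BrCc1ccccc1
Why: Williamson etherification of the phenoxide with a benzylic halide should proceed cleanly and masks the ring B oxygen against ketenes and organometallics.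

Step 2
Reactants: 2 1-(benzyloxy)-4-bromo-2-iodobenzene; 3 2-chloro-1,1-dimethoxyethane
Product: 6 1-(benzyloxy)-4-bromo-2-(methoxyethynyl)benzene, via lithium methoxyacetylide 4 (not isolated), via methoxyethynylzinc chloride 5 (not isolated)
Conditions: Et2NH, n-BuLi, THF, 0 °C (LiNEt2, 3 equiv per 3); 3 (1.5 equiv), 0 °C to rt; ZnCl2, THF, 0 °C; 2, Pd(PPh3)4 (5 mol%), rt; chromatography on Et3N-deactivated silica
Reagents that add atoms: none
Why: Threefold amide treatment of the chloroacetal (two eliminations and one deprotonation) should give the alkoxyacetylide, and Negishi coupling of its zinc derivative should occur only at C–I, which adds oxidatively to zerovalent palladium far faster than C–Br at room temperature.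

Step 3
Reactants: 6 1-(benzyloxy)-4-bromo-2-(methoxyethynyl)benzene; 7 3-ethoxycyclobut-2-en-1-one
Product: 12 2-[2-(benzyloxy)-5-bromophenyl]-5-ethoxy-3-methoxyphenol, via vinylketene 8 (not isolated), via vinylcyclobutenone 9 (not isolated), via dienylketene 10 (not isolated), via cyclohexadienone 11 (not isolated)
Conditions: 7 (1.5 equiv), toluene, 80 °C then 110 °C, sealed tube, Ar; then K2CO3, MeOH, rt
Reagents that add atoms: none
Why: Heat should open 7 by 4π electrocyclic ring opening to vinylketene 8, whose ketene carbon is attacked by the nucleophilic, aryl-bearing carbon of ynol ether 6 in a regioselective [2+2] cycloaddition to give 9; this opens again to dienylketene 10, which closes ring A by thermal disrotatory 6π electrocyclisation to dienone 11 and tautomerises to phenol 12 (Danheiser benzannulation of a cyclobutenone with an alkynyl ether). The two new skeletal bonds are flavone C8–C8a and C6–C7, and the 6π closure rejoins the former cyclobutenone C1 and C4 as C8a–C4a. No stereocentre survives, since the sp3 carbon of 9 becomes an aromatic CH. The only selectivity needed is the regiochemistry of the [2+2] event; the polarisation of the ynol ether secures it, so the ketene oxygen ends as the single free OH ortho to the aryl group, the ynol OMe on the other ortho carbon and the OEt para. A methyl ynol ether cannot lose an alkene by retro-ene fragmentation and should tolerate the temperature; 7 is used in excess because the product phenol can trap 8, and the methanolysis should return any such aryl ester to 12.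

Step 4
Reactants: 12 2-[2-(benzyloxy)-5-bromophenyl]-5-ethoxy-3-methoxyphenol
Product: 14 3-[2-(benzyloxy)-5-bromophenyl]-6-ethoxy-2-hydroxy-4-methoxybenzaldehyde, via hydroxymethylphenol 13 (not isolated)
Conditions: MgCl2, Et3N, (CH2O)n, MeCN, reflux
Reagents that add atoms: paraformaldehyde (formaldehyde), C=O
Why: Magnesium phenoxide-directed ortho-formylation (Casnati–Skattebøl) delivers formaldehyde only to the carbon ortho to the free OH, here the single open ortho position (future C4a), and a second formaldehyde oxidises the benzylic alcohol by hydride transfer.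

Step 5
Reactants: 14 3-[2-(benzyloxy)-5-bromophenyl]-6-ethoxy-2-hydroxy-4-methoxybenzaldehyde; 15 1-ethynyl-4-methoxybenzene
Product: 17 1-{3-[2-(benzyloxy)-5-bromophenyl]-6-ethoxy-2-hydroxy-4-methoxyphenyl}-3-(4-methoxyphenyl)prop-2-yn-1-ol (racemic), via lithium acetylide 16 (not isolated)
Conditions: 15 (3 equiv), n-BuLi (2.9 equiv), THF, −78 °C; then 14, −78 °C to rt; aq. NH4Cl
Reagents that add atoms: none
Why: Excess lithium acetylide should first deprotonate the phenol and then add 1,2 to the aldehyde, while an acetylide does not exchange with the aryl bromide; the carbinol centre is removed in the next step.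

Step 6
Reactants: 17 propargylic alcohol from step 5
Product: 18 1-{3-[2-(benzyloxy)-5-bromophenyl]-6-ethoxy-2-hydroxy-4-methoxyphenyl}-3-(4-methoxyphenyl)prop-2-yn-1-one
Conditions: activated MnO2, CH2Cl2, rt
Reagents that add atoms: none
Why: MnO2 oxidises a benzylic and propargylic alcohol selectively, and the resulting ynone is stabilised by its hydrogen bond to the ortho OH.

Step 7
Reactants: 18 ynone from step 6
Product: 20 8-[2-(benzyloxy)-5-bromophenyl]-5-ethoxy-7-methoxy-2-(4-methoxyphenyl)-4H-chromen-4-one, via enaminone 19 (not isolated)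
Conditions: Et2NH (5 equiv), EtOH, reflux
Reagents that add atoms: none
Why: Conjugate addition of the amine gives a β-enaminone that can close only in the 6-endo sense by addition–elimination of the phenol, so the flavone should form without the 5-exo aurone.

Step 8
Reactants: 20 flavone from step 7
Product: 21 8-(5-bromo-2-hydroxyphenyl)-5-hydroxy-7-methoxy-2-(4-methoxyphenyl)-4H-chromen-4-one
Conditions: BCl3 (5 equiv), C6HMe5, CH2Cl2, −78 °C to rt; aq. NaHCO3
Reagents that add atoms: none
Why: BCl3 chelated between C4=O and O5 cleaves the peri ethyl ether and also the benzyl ether (pentamethylbenzene traps the benzyl cation); the unchelated methyl ethers at C7 and on the anisyl ring should survive, and no stereocentre yet exists to suffer from the Lewis acid.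

Step 9
Reactants: 21 dihydroxy flavone from step 8
Product: 22 8-[2-(benzyloxy)-5-bromophenyl]-5-hydroxy-7-methoxy-2-(4-methoxyphenyl)-4H-chromen-4-one
Conditions: BnBr (1.1 equiv), K2CO3, acetone, 50 °C
Reagents that add atoms: benzyl bromide, BrCc1ccccc1
Why: Williamson benzylation occurs selectively at the ring B phenol, because the 5-OH is tied up in a hydrogen bond to the C4 carbonyl; this keeps a p-hydroxyaryl group out of the coupling step and away from the new stereocentre under base.

Step 10
Reactants: 22 bromide from step 9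
Product: 23 8-[2-(benzyloxy)-5-(4,4,5,5-tetramethyl-1,3,2-dioxaborolan-2-yl)phenyl]-5-hydroxy-7-methoxy-2-(4-methoxyphenyl)-4H-chromen-4-one
Conditions: B2pin2, Pd(dppf)Cl2 (5 mol%), KOAc, 1,4-dioxane, 90 °C
Reagents that add atoms: bis(pinacolato)diboron, CC1(C)OB(OC1(C)C)B1OC(C)(C)C(C)(C)O1
Why: Miyaura borylation of an aryl bromide with acetate as base tolerates the chelated phenol and the flavone.

Step 11
Reactants: 23 pinacol boronate from step 10
Product: 24 {4-(benzyloxy)-3-[5-hydroxy-7-methoxy-2-(4-methoxyphenyl)-4-oxo-4H-chromen-8-yl]phenyl}boronic acid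
Conditions: NaIO4, NH4OAc, acetone/H2O, rt
Reagents that add atoms: water, O
Why: Periodate destroys the pinacol set free by hydrolysis and so drives the ester to the boronic acid, the boron species needed for mild rhodium transmetalation.

Step 12
Reactants: 25 1-(2,6-dihydroxy-4-methoxyphenyl)ethan-1-one
Product: 27 5-hydroxy-7-methoxy-4H-chromen-4-one, via enaminone 26 (not isolated)
Conditions: Me2NCH(OMe)2, toluene, 90 °C; then conc. HCl, EtOH, 60 °C
Reagents that add atoms: N,N-dimethylformamide dimethyl acetal, COC(OC)N(C)C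
Why: Enaminone formation at the methyl ketone followed by acid-promoted addition–elimination of a phenol OH is the standard chromone synthesis, and either of the two equivalent OH groups gives the same product.

Step 13
Reactants: 24 boronic acid from step 11; 27 5-hydroxy-7-methoxy-4H-chromen-4-one
Product: 28 (2S)-2-{4-(benzyloxy)-3-[5-hydroxy-7-methoxy-2-(4-methoxyphenyl)-4-oxo-4H-chromen-8-yl]phenyl}-5-hydroxy-7-methoxy-2,3-dihydro-4H-chromen-4-one
Conditions: [RhCl(C2H4)2]2 (2.5 mol%), (S)-2,2'-bis[bis(3,4,5-trifluorophenyl)phosphino]-6,6'-dimethoxy-1,1'-biphenyl (5.5 mol%), aq. KOH (10 mol%), 27 (2 equiv), toluene/H2O, 30 °C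
Reagents that add atoms: none
Why: In this Hayashi–Miyaura asymmetric 1,4-addition the aryl group passes from boron to rhodium and inserts the chromone C2=C3 bond on the face left open by the C2-symmetric (S)-bisphosphine, which sets (2S) by catalyst control, and water releases the flavanone; the 2-aryl-substituted enone of the flavone half is too hindered to accept an aryl group.

Step 14
Reactants: 28 benzyl ether from step 13
Product: 29 (2S)-5-hydroxy-2-{4-hydroxy-3-[5-hydroxy-7-methoxy-2-(4-methoxyphenyl)-4-oxo-4H-chromen-8-yl]phenyl}-7-methoxy-2,3-dihydro-4H-chromen-4-one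
Conditions: H2 (1 atm), 10% Pd/C, EtOAc/THF, rt
Reagents that add atoms: none
Why: Hydrogenolysis of the aryl benzyl ether under neutral conditions should be faster than reduction of the flavone C2=C3 bond or cleavage of the flavanone C2–O bond, and it leaves the base-sensitive (2S) centre untouched.

**Compound list**

1 | 4-bromo-2-iodophenol | Oc1ccc(Br)cc1I | starting material
2 | 1-(benzyloxy)-4-bromo-2-iodobenzene | Brc1ccc(OCc2ccccc2)c(I)c1 | intermediate
3 | 2-chloro-1,1-dimethoxyethane (chloroacetaldehyde dimethyl acetal) | COC(CCl)OC | starting material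
4 | lithium methoxyacetylide | [Li]C#COC | intermediate
5 | methoxyethynylzinc chloride | COC#C[Zn]Cl | intermediate
6 | 1-(benzyloxy)-4-bromo-2-(methoxyethynyl)benzene (precursor of the key step) | COC#Cc1cc(Br)ccc1OCc1ccccc1 | intermediate
7 | 3-ethoxycyclobut-2-en-1-one | CCOC1=CC(=O)C1 | starting material
8 | 3-ethoxybuta-1,3-dien-1-one (vinylketene) | CCOC(=C)C=C=O | intermediate
9 | 2-[2-(benzyloxy)-5-bromophenyl]-4-(1-ethoxyethenyl)-3-methoxycyclobut-2-en-1-one (racemic) | CCOC(=C)C1C(OC)=C(c2cc(Br)ccc2OCc2ccccc2)C1=O | intermediate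
10 | (3E)-2-[2-(benzyloxy)-5-bromophenyl]-5-ethoxy-3-methoxyhexa-1,3,5-trien-1-one (dienylketene) | C=C(OCC)/C=C(OC)\C(=C=O)c1cc(Br)ccc1OCc1ccccc1 | intermediate
11 | 2-[2-(benzyloxy)-5-bromophenyl]-5-ethoxy-3-methoxycyclohexa-2,4-dien-1-one | CCOC1=CC(OC)=C(c2cc(Br)ccc2OCc2ccccc2)C(=O)C1 | intermediate
12 | 2-[2-(benzyloxy)-5-bromophenyl]-5-ethoxy-3-methoxyphenol (product of the key step) | CCOc1cc(O)c(-c2cc(Br)ccc2OCc2ccccc2)c(OC)c1 | intermediate
13 | 2-[2-(benzyloxy)-5-bromophenyl]-5-ethoxy-6-(hydroxymethyl)-3-methoxyphenol | CCOc1cc(OC)c(-c2cc(Br)ccc2OCc2ccccc2)c(O)c1CO | intermediate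
14 | 3-[2-(benzyloxy)-5-bromophenyl]-6-ethoxy-2-hydroxy-4-methoxybenzaldehyde | CCOc1cc(OC)c(-c2cc(Br)ccc2OCc2ccccc2)c(O)c1C=O | intermediate
15 | 1-ethynyl-4-methoxybenzene | C#Cc1ccc(OC)cc1 | starting material
16 | lithium (4-methoxyphenyl)acetylide | [Li]C#Cc1ccc(OC)cc1 | intermediate
17 | 1-{3-[2-(benzyloxy)-5-bromophenyl]-6-ethoxy-2-hydroxy-4-methoxyphenyl}-3-(4-methoxyphenyl)prop-2-yn-1-ol (racemic) | CCOc1cc(OC)c(-c2cc(Br)ccc2OCc2ccccc2)c(O)c1C(O)C#Cc1ccc(OC)cc1 | intermediate
18 | 1-{3-[2-(benzyloxy)-5-bromophenyl]-6-ethoxy-2-hydroxy-4-methoxyphenyl}-3-(4-methoxyphenyl)prop-2-yn-1-one | CCOc1cc(OC)c(-c2cc(Br)ccc2OCc2ccccc2)c(O)c1C(=O)C#Cc1ccc(OC)cc1 | intermediate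
19 | 1-{3-[2-(benzyloxy)-5-bromophenyl]-6-ethoxy-2-hydroxy-4-methoxyphenyl}-3-(diethylamino)-3-(4-methoxyphenyl)prop-2-en-1-one (geometric isomers) | CCOc1cc(OC)c(-c2cc(Br)ccc2OCc2ccccc2)c(O)c1C(=O)C=C(N(CC)CC)c1ccc(OC)cc1 | intermediate
20 | 8-[2-(benzyloxy)-5-bromophenyl]-5-ethoxy-7-methoxy-2-(4-methoxyphenyl)-4H-chromen-4-one | CCOc1cc(OC)c(-c2cc(Br)ccc2OCc2ccccc2)c2oc(-c3ccc(OC)cc3)cc(=O)c12 | intermediate
21 | 8-(5-bromo-2-hydroxyphenyl)-5-hydroxy-7-methoxy-2-(4-methoxyphenyl)-4H-chromen-4-one | COc1ccc(-c2cc(=O)c3c(O)cc(OC)c(-c4cc(Br)ccc4O)c3o2)cc1 | intermediate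
22 | 8-[2-(benzyloxy)-5-bromophenyl]-5-hydroxy-7-methoxy-2-(4-methoxyphenyl)-4H-chromen-4-one | COc1ccc(-c2cc(=O)c3c(O)cc(OC)c(-c4cc(Br)ccc4OCc4ccccc4)c3o2)cc1 | intermediate
23 | 8-[2-(benzyloxy)-5-(4,4,5,5-tetramethyl-1,3,2-dioxaborolan-2-yl)phenyl]-5-hydroxy-7-methoxy-2-(4-methoxyphenyl)-4H-chromen-4-one | COc1ccc(-c2cc(=O)c3c(O)cc(OC)c(-c4cc(B5OC(C)(C)C(C)(C)O5)ccc4OCc4ccccc4)c3o2)cc1 | intermediate
24 | {4-(benzyloxy)-3-[5-hydroxy-7-methoxy-2-(4-methoxyphenyl)-4-oxo-4H-chromen-8-yl]phenyl}boronic acid | COc1ccc(-c2cc(=O)c3c(O)cc(OC)c(-c4cc(B(O)O)ccc4OCc4ccccc4)c3o2)cc1 | intermediate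
25 | 1-(2,6-dihydroxy-4-methoxyphenyl)ethan-1-one | CC(=O)c1c(O)cc(OC)cc1O | starting material
26 | (E)-1-(2,6-dihydroxy-4-methoxyphenyl)-3-(dimethylamino)prop-2-en-1-one | CN(C)/C=C/C(=O)c1c(O)cc(OC)cc1O | intermediate
27 | 5-hydroxy-7-methoxy-4H-chromen-4-one | COc1cc(O)c2c(c1)occc2=O | intermediate
28 | (2S)-2-{4-(benzyloxy)-3-[5-hydroxy-7-methoxy-2-(4-methoxyphenyl)-4-oxo-4H-chromen-8-yl]phenyl}-5-hydroxy-7-methoxy-2,3-dihydro-4H-chromen-4-one | COc1ccc(-c2cc(=O)c3c(O)cc(OC)c(-c4cc([C@@H]5CC(=O)c6c(O)cc(OC)cc6O5)ccc4OCc4ccccc4)c3o2)cc1 | intermediate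
29 | (2S)-5-hydroxy-2-{4-hydroxy-3-[5-hydroxy-7-methoxy-2-(4-methoxyphenyl)-4-oxo-4H-chromen-8-yl]phenyl}-7-methoxy-2,3-dihydro-4H-chromen-4-one | COc1ccc(-c2cc(=O)c3c(O)cc(OC)c(-c4cc([C@@H]5CC(=O)c6c(O)cc(OC)cc6O5)ccc4O)c3o2)cc1 | target

**Step count and risks**

Total step count: 14. Longest linear sequence: 13 (steps 1 to 11, then 13 and 14); step 12 is a one-step branch.

Steps most likely to fail:

Step 3. The vinylketene may be consumed by dimerisation or by O-acylation of the product phenol faster than it adds to the hindered, aryl-conjugated ynol ether, and the donor-substituted cyclobutenone is a little-tested partner. The fallback gives up the benzannulation and forms the C8–aryl bond by cross-coupling on a finished flavone; it sets out from 2 and comes back at 21. Iodine–magnesium exchange on 2 (i-PrMgCl·LiCl, THF, −30 °C, selective for C–I), then B(OMe)3 and aqueous acid, should give [2-(benzyloxy)-5-bromophenyl]boronic acid F1. Purchased 5,7-dimethoxy-2-(4-methoxyphenyl)-4H-chromen-4-one (COc1ccc(-c2cc(=O)c3c(OC)cc(OC)cc3o2)cc1) is iodinated with I2 and CF3CO2Ag in CH2Cl2, which in the 5-O-methyl series goes to C8, to give 8-iodo-5,7-dimethoxy-2-(4-methoxyphenyl)-4H-chromen-4-one F2. Suzuki–Miyaura coupling of F1 with F2 (Pd(PPh3)4, Na2CO3, DME/H2O, 80 °C; the C–I bond reacts before C–Br) should give 8-[2-(benzyloxy)-5-bromophenyl]-5,7-dimethoxy-2-(4-methoxyphenyl)-4H-chromen-4-one F3. BCl3 with pentamethylbenzene then removes the benzyl group and the chelated 5-O-methyl group and gives 21.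

Step 13. Protodeboronation of the electron-rich boronic acid, base-induced opening of the chromone, or β-aryloxide elimination from the rhodium enolate may outrun productive insertion, and facial selectivity may fall short with the chelated 5-hydroxychromone. The fallback builds the flavanone by chalcone closure and resolution; it sets out from 22 and comes back at 28. Reductive carbonylation of 22 (Pd(OAc)2, di(1-adamantyl)-n-butylphosphine, CO/H2, TMEDA, toluene, 100 °C) should give 4-(benzyloxy)-3-[5-hydroxy-7-methoxy-2-(4-methoxyphenyl)-4-oxo-4H-chromen-8-yl]benzaldehyde F4. Ketone 25 is mono-protected (MOMCl, i-Pr2NEt, CH2Cl2) to 1-[2-hydroxy-4-methoxy-6-(methoxymethoxy)phenyl]ethan-1-one F5. Claisen–Schmidt condensation of F4 with F5 (KOH, EtOH/THF, rt) should give the (E)-chalcone F6. HCl in MeOH/THF removes the MOM group to give the 2',6'-dihydroxychalcone F7, which closes on heating with NaOAc in EtOH to the racemic flavanone F8; both OH groups lead to the same product. Preparative HPLC on a polysaccharide chiral stationary phase separates the (2S)-enantiomer, 28.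

Step 2. Hydration or oligomerisation of the acid-sensitive ynol ether during coupling and isolation, slow transmetalation of the alkoxyethynylzinc reagent, or competing reaction at C–Br may erode the coupling. The fallback makes the ynol ether by elimination and not by cross-coupling; it sets out from 2 and comes back at 6. Iodine–magnesium exchange on 2 (i-PrMgCl·LiCl, THF, −30 °C) and acylation with purchased N,2-dimethoxy-N-methylacetamide (COCC(=O)N(C)OC) should give 1-[2-(benzyloxy)-5-bromophenyl]-2-methoxyethan-1-one F9. Enolisation and O-sulfonylation (LiN(SiMe3)2, PhNTf2, THF, −78 °C) give 1-[2-(benzyloxy)-5-bromophenyl]-2-methoxyethenyl trifluoromethanesulfonate F10, whose geometry is not controlled. Elimination with KOt-Bu in THF at −78 °C then gives 6.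

**Further compounds**

F1 | step 3 | [2-(benzyloxy)-5-bromophenyl]boronic acid | OB(O)c1cc(Br)ccc1OCc1ccccc1
F2 | step 3 | 8-iodo-5,7-dimethoxy-2-(4-methoxyphenyl)-4H-chromen-4-one | COc1ccc(-c2cc(=O)c3c(OC)cc(OC)c(I)c3o2)cc1
F3 | step 3 | 8-[2-(benzyloxy)-5-bromophenyl]-5,7-dimethoxy-2-(4-methoxyphenyl)-4H-chromen-4-one | COc1ccc(-c2cc(=O)c3c(OC)cc(OC)c(-c4cc(Br)ccc4OCc4ccccc4)c3o2)cc1
F4 | step 13 | 4-(benzyloxy)-3-[5-hydroxy-7-methoxy-2-(4-methoxyphenyl)-4-oxo-4H-chromen-8-yl]benzaldehyde | COc1ccc(-c2cc(=O)c3c(O)cc(OC)c(-c4cc(C=O)ccc4OCc4ccccc4)c3o2)cc1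
F5 | step 13 | 1-[2-hydroxy-4-methoxy-6-(methoxymethoxy)phenyl]ethan-1-one | CC(=O)c1c(O)cc(OC)cc1OCOC
F6 | step 13 | (E)-3-{4-(benzyloxy)-3-[5-hydroxy-7-methoxy-2-(4-methoxyphenyl)-4-oxo-4H-chromen-8-yl]phenyl}-1-[2-hydroxy-4-methoxy-6-(methoxymethoxy)phenyl]prop-2-en-1-one | COCOc1cc(OC)cc(O)c1C(=O)/C=C/c1ccc(OCc2ccccc2)c(c1)-c1c(OC)cc(O)c2c(=O)cc(-c3ccc(OC)cc3)oc12
F7 | step 13 | (E)-3-{4-(benzyloxy)-3-[5-hydroxy-7-methoxy-2-(4-methoxyphenyl)-4-oxo-4H-chromen-8-yl]phenyl}-1-(2,6-dihydroxy-4-methoxyphenyl)prop-2-en-1-one | COc1cc(O)c(C(=O)/C=C/c2ccc(OCc3ccccc3)c(c2)-c2c(OC)cc(O)c3c(=O)cc(-c4ccc(OC)cc4)oc23)c(O)c1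
F8 | step 13 | racemic 2-{4-(benzyloxy)-3-[5-hydroxy-7-methoxy-2-(4-methoxyphenyl)-4-oxo-4H-chromen-8-yl]phenyl}-5-hydroxy-7-methoxy-2,3-dihydro-4H-chromen-4-one | COc1ccc(-c2cc(=O)c3c(O)cc(OC)c(-c4cc(C5CC(=O)c6c(O)cc(OC)cc6O5)ccc4OCc4ccccc4)c3o2)cc1
F9 | step 2 | 1-[2-(benzyloxy)-5-bromophenyl]-2-methoxyethan-1-one | COCC(=O)c1cc(Br)ccc1OCc1ccccc1
F10 | step 2 | 1-[2-(benzyloxy)-5-bromophenyl]-2-methoxyethenyl trifluoromethanesulfonate | COC=C(OS(=O)(=O)C(F)(F)F)c1cc(Br)ccc1OCc1ccccc1
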